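**Plan**

- Locants: oxolane O1, C2–C5; flavan ring A (benzene, C4a–C8a) and ring C (pyran, O1, C2–C4). Retrosynthetic cuts: the ten O–benzyl bonds; the aryl–C(=O) bond of the ketone on oxolane C3; the O1–C8a aryl ether bond of ring C; the bond from C6 of ring A to the diarylmethine carbon; the oxolane O1–C5 and C2–C3 bonds (back to a donor–acceptor cyclopropane and an aldehyde); the C2–aryl and C3–C4 bonds of the flavan chain.
- Forward order: enal → cyclopropane → (3+2) annulation gives the oxolane, taken on to carbinol 14. The ring A piece 22 is made from 5-bromo-2,4-dihydroxybenzaldehyde. The two are joined at C6, the chain ketone is reduced, ring C is closed as the last ring, then the aryl ketone is installed and all benzyl ethers are removed.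
- Feature used: on ring A the target has hydrogen on C8, which is the neighbour of the ether carbon C8a, while C6 lies between the oxygens on C5 and C7. A bromine parked on C8 first leaves C6 as the only nucleophilic ring carbon for the union. It is then lost together with H-8a to give the C8–C8a aryne, which the C2 alkoxide (tether C3–C4–C4a) can reach only at C8a.
- Stereochemistry: cyclopropane carbons by amine catalysis; oxolane C5 by inversion and C2 by the cis-selective closure in the annulation; C3 by equilibration; the diarylmethine carbon by 1,3-allylic strain control in the union. Flavan C3 comes from an oxazolidinone auxiliary and C2 from chelation-controlled reduction; both are kept in the ring closure because no bond to C2 or C3 is broken.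

Key step: step 17

Remark: carbinol 14 is carried as a mixture of epimers at the hydroxyl-bearing carbon, which becomes planar in step 15; compounds 1, 2, 4, 8, 13, 15, 19 and 28 are taken as commercially available.

**Route**

Step 1
Reactants: 1 2,4-bis(benzyloxy)benzaldehyde; 2 (triphenyl-λ5-phosphanylidene)acetaldehyde
Product: 3 (2E)-3-[2,4-bis(benzyloxy)phenyl]prop-2-enal
Conditions: toluene, 90 °C
Reagents that add atoms: none
Why: Wittig reaction of an aryl aldehyde with a stabilised ylide, which should give the (E)-enal and stop after one homologation because the conjugated product is the poorer electrophile.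

Step 2
Reactants: 3 (2E)-3-[2,4-bis(benzyloxy)phenyl]prop-2-enal; 4 dimethyl 2-bromomalonate
Product: 5 dimethyl (2R,3S)-2-[2,4-bis(benzyloxy)phenyl]-3-formylcyclopropane-1,1-dicarboxylate
Conditions: (R)-α,α-diphenyl-2-pyrrolidinemethanol trimethylsilyl ether (20 mol %), 2,6-lutidine, CH2Cl2, 0 °C to rt
Reagents that add atoms: none
Why: Organocatalytic Michael-initiated ring closure: the (R)-prolinol ether forms an (E)-iminium ion with one face shielded, so the bromomalonate should add to the β-carbon from the open face and the resulting enamine displaces bromide to close the trans cyclopropane, which sets both ring stereocentres.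

Step 3
Reactants: 5 dimethyl (2R,3S)-2-[2,4-bis(benzyloxy)phenyl]-3-formylcyclopropane-1,1-dicarboxylate
Product: 7 dimethyl (2R,3S)-2-[2,4-bis(benzyloxy)phenyl]-3-{[tert-butyl(diphenyl)silyl]oxymethyl}cyclopropane-1,1-dicarboxylate, via hydroxymethyl cyclopropane 6 (not isolated)
Conditions: NaBH4, MeOH–CH2Cl2, −40 °C; crude alcohol at once into t-BuPh2SiCl, imidazole, DMF, 0 °C to rt
Reagents that add atoms: tert-butyl(chloro)diphenylsilane, CC(C)(C)[Si](Cl)(c1ccccc1)c1ccccc1
Why: Chemoselective borohydride reduction of the aldehyde beside the malonate esters, followed without purification by silylation so that the cis hydroxy ester cannot lactonise; neither stereocentre is touched.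

Step 4
Reactants: 7 dimethyl (2R,3S)-2-[2,4-bis(benzyloxy)phenyl]-3-{[tert-butyl(diphenyl)silyl]oxymethyl}cyclopropane-1,1-dicarboxylate; 8 4-(benzyloxy)benzaldehyde
Product: 9 dimethyl (2S,4S,5S)-2-[4-(benzyloxy)phenyl]-5-[2,4-bis(benzyloxy)phenyl]-4-{[tert-butyl(diphenyl)silyl]oxymethyl}oxolane-3,3-dicarboxylate
Conditions: Sn(OTf)2 (10 mol %), 4 Å molecular sieves, CH2Cl2, −40 to −10 °C
Reagents that add atoms: none
Why: Lewis-acid-catalysed (3+2) annulation of a donor–acceptor cyclopropane with an aldehyde, in which the aldehyde oxygen should open the tin-chelated malonate at the benzylic carbon with inversion (placing the C5 aryl group cis to the C4 side chain) and the malonate then closes on the oxocarbenium carbon through an envelope that sets the C2 aryl group cis to the C5 aryl group, C4 being carried over unchanged.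

Step 5
Reactants: 9 dimethyl (2S,4S,5S)-2-[4-(benzyloxy)phenyl]-5-[2,4-bis(benzyloxy)phenyl]-4-{[tert-butyl(diphenyl)silyl]oxymethyl}oxolane-3,3-dicarboxylate
Product: 10 methyl (2R,3R,4S,5S)-2-[4-(benzyloxy)phenyl]-5-[2,4-bis(benzyloxy)phenyl]-4-{[tert-butyl(diphenyl)silyl]oxymethyl}oxolane-3-carboxylate
Conditions: LiCl, H2O, DMSO, 150 °C; then NaOMe (cat.), MeOH, rt
Reagents that add atoms: none
Why: Krapcho dealkoxycarbonylation followed by base equilibration of the remaining ester, which should settle trans to both the C2 aryl group and the C4 side chain because these share the opposite face, so C3 is set under thermodynamic control.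

Step 6
Reactants: 10 methyl (2R,3R,4S,5S)-2-[4-(benzyloxy)phenyl]-5-[2,4-bis(benzyloxy)phenyl]-4-{[tert-butyl(diphenyl)silyl]oxymethyl}oxolane-3-carboxylate
Product: 11 methyl (2R,3R,4S,5S)-2-[4-(benzyloxy)phenyl]-5-[2,4-bis(benzyloxy)phenyl]-4-(hydroxymethyl)oxolane-3-carboxylate
Conditions: Bu4NF, AcOH, THF, 0 °C to rt
Reagents that add atoms: none
Why: Fluoride cleavage of the silyl ether, buffered with acetic acid so that the ester and its alpha centre are left alone; the freed alcohol is trans to the ester and cannot lactonise.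

Step 7
Reactants: 11 methyl (2R,3R,4S,5S)-2-[4-(benzyloxy)phenyl]-5-[2,4-bis(benzyloxy)phenyl]-4-(hydroxymethyl)oxolane-3-carboxylate
Product: 12 methyl (2R,3R,4R,5S)-2-[4-(benzyloxy)phenyl]-5-[2,4-bis(benzyloxy)phenyl]-4-formyloxolane-3-carboxylate
Conditions: Dess–Martin periodinane, NaHCO3, CH2Cl2, 0 °C; used at once
Reagents that add atoms: none
Why: Dess–Martin oxidation under buffered conditions, mild enough to leave the now enolisable C4 centre intact.

Step 8
Reactants: 12 methyl (2R,3R,4R,5S)-2-[4-(benzyloxy)phenyl]-5-[2,4-bis(benzyloxy)phenyl]-4-formyloxolane-3-carboxylate; 13 [4-(benzyloxy)phenyl]magnesium bromide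
Product: 14 methyl (2R,3R,4S,5S)-2-[4-(benzyloxy)phenyl]-4-{[4-(benzyloxy)phenyl](hydroxy)methyl}-5-[2,4-bis(benzyloxy)phenyl]oxolane-3-carboxylate (both carbinol epimers)
Conditions: THF, −78 °C
Reagents that add atoms: none
Why: Grignard addition to the aldehyde at −78 °C, where the methyl ester does not react; the new carbinol centre is left uncontrolled because it is made planar in step 15.

Step 9
Reactants: 15 5-bromo-2,4-dihydroxybenzaldehyde
Product: 16 2,4-bis(benzyloxy)-5-bromobenzaldehyde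
Conditions: BnBr, K2CO3, DMF, 60 °C
Reagents that add atoms: benzyl bromide, BrCc1ccccc1
Why: Williamson ether synthesis on both phenols; the ring keeps hydrogen at the carbons that become C6 and C8a and bromine at the carbon that becomes C8.

Step 10
Reactants: 16 2,4-bis(benzyloxy)-5-bromobenzaldehyde
Product: 17 [2,4-bis(benzyloxy)-5-bromophenyl]methanol
Conditions: NaBH4, MeOH–THF, 0 °C
Reagents that add atoms: none
Why: Borohydride reduction of the aryl aldehyde to the benzylic alcohol.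

Step 11
Reactants: 17 [2,4-bis(benzyloxy)-5-bromophenyl]methanol
Product: 18 1,5-bis(benzyloxy)-2-bromo-4-(bromomethyl)benzene
Conditions: PBr3, Et2O, 0 °C; used crude
Reagents that add atoms: phosphorus tribromide, BrP(Br)Br
Why: Conversion of a benzylic alcohol into the bromide with PBr3 at low temperature; the electron-rich bromide is taken on without chromatography.

Step 12
Reactants: 18 1,5-bis(benzyloxy)-2-bromo-4-(bromomethyl)benzene; 19 (4S)-4-benzyl-3-[(benzyloxy)acetyl]-1,3-oxazolidin-2-one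
Product: 20 (4S)-4-benzyl-3-{(2R)-2-(benzyloxy)-3-[2,4-bis(benzyloxy)-5-bromophenyl]propanoyl}-1,3-oxazolidin-2-one
Conditions: NaN(SiMe3)2, THF, −78 °C; then 18, −78 to −40 °C
Reagents that add atoms: none
Why: Evans auxiliary alkylation: the chelated (Z)-sodium enolate of the glycolate imide should be benzylated on the face opposite the 4-benzyl group, which sets the (R) centre that becomes C3 of the flavan.

Step 13
Reactants: 20 (4S)-4-benzyl-3-{(2R)-2-(benzyloxy)-3-[2,4-bis(benzyloxy)-5-bromophenyl]propanoyl}-1,3-oxazolidin-2-one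
Product: 21 (2R)-2-(benzyloxy)-3-[2,4-bis(benzyloxy)-5-bromophenyl]-N-methoxy-N-methylpropanamide
Conditions: MeNH(OMe)·HCl, AlMe3, CH2Cl2, 0 °C to rt; 1 M HCl work-up
Reagents that add atoms: N,O-dimethylhydroxylamine hydrochloride, CNOC.Cl
Why: Aluminium-amide transamination of the imide to the Weinreb amide with release of the auxiliary, a process that does not touch the alpha centre.

Step 14
Reactants: 21 (2R)-2-(benzyloxy)-3-[2,4-bis(benzyloxy)-5-bromophenyl]-N-methoxy-N-methylpropanamide; 13 [4-(benzyloxy)phenyl]magnesium bromide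
Product: 22 (2R)-2-(benzyloxy)-1-[4-(benzyloxy)phenyl]-3-[2,4-bis(benzyloxy)-5-bromophenyl]propan-1-one
Conditions: THF, −20 to 0 °C
Reagents that add atoms: none
Why: Weinreb ketone synthesis; the chelated tetrahedral intermediate should prevent both over-addition and enolisation of the alpha-alkoxy ketone.

Step 15
Reactants: 14 methyl (2R,3R,4S,5S)-2-[4-(benzyloxy)phenyl]-4-{[4-(benzyloxy)phenyl](hydroxy)methyl}-5-[2,4-bis(benzyloxy)phenyl]oxolane-3-carboxylate; 22 (2R)-2-(benzyloxy)-1-[4-(benzyloxy)phenyl]-3-[2,4-bis(benzyloxy)-5-bromophenyl]propan-1-one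
Product: 24 methyl (2R,3R,4R,5S)-2-[4-(benzyloxy)phenyl]-4-{(S)-[4-(benzyloxy)phenyl][2,6-bis(benzyloxy)-3-bromo-5-{(2R)-2-(benzyloxy)-3-[4-(benzyloxy)phenyl]-3-oxopropyl}phenyl]methyl}-5-[2,4-bis(benzyloxy)phenyl]oxolane-3-carboxylate, via trichloroacetimidate 23 (not isolated)
Conditions: Cl3CCN, DBU (cat.), CH2Cl2, 0 °C; concentrate; 22 (1.5 equiv), Me3SiOTf (10 mol %), 4 Å molecular sieves, CH2Cl2, −78 °C
Reagents that add atoms: none
Why: Friedel–Crafts alkylation through a benzylic trichloroacetimidate: Me3SiOTf should ionise only the imidate at −78 °C, arene 22 can react only at the carbon between its two benzyloxy groups because the other activated position carries bromine, and the cation, held by 1,3-allylic strain with H-4 of the oxolane in its plane, should be attacked from the side of C3 and away from the cis aryl group on C5, which gives the (S) diarylmethine centre.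

Step 16
Reactants: 24 (the ketone from step 15)
Product: 25 methyl (2R,3R,4R,5S)-2-[4-(benzyloxy)phenyl]-4-{(S)-[4-(benzyloxy)phenyl][2,6-bis(benzyloxy)-3-bromo-5-{(2R,3S)-2-(benzyloxy)-3-[4-(benzyloxy)phenyl]-3-hydroxypropyl}phenyl]methyl}-5-[2,4-bis(benzyloxy)phenyl]oxolane-3-carboxylate
Conditions: Zn(BH4)2, Et2O–CH2Cl2, −30 °C
Reagents that add atoms: none
Why: Chelation-controlled reduction of an alpha-alkoxy ketone: zinc bridges the carbonyl and benzyloxy oxygens and hydride should arrive anti to the arylmethyl group, giving the anti alcohol (the future C2 of the flavan), while the methyl ester is inert.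

Step 17
Reactants: 25 (the bromo alcohol from step 16)
Product: 27 methyl (2R,3R,4R,5S)-2-[4-(benzyloxy)phenyl]-4-{(S)-[4-(benzyloxy)phenyl][(2S,3R)-3,5,7-tris(benzyloxy)-2-[4-(benzyloxy)phenyl]-3,4-dihydro-2H-chromen-6-yl]methyl}-5-[2,4-bis(benzyloxy)phenyl]oxolane-3-carboxylate, via aryne 26 (not isolated)
Conditions: lithium 2,2,6,6-tetramethylpiperidide (6 equiv), THF, −78 to −20 °C; then MeOH, rt
Reagents that add atoms: none
Why: The amide base first forms the C2 alkoxide and the ester enolate and then removes H-8a, the only hydrogen on ring A, which lies ortho to bromine; loss of LiBr gives the C8–C8a aryne, the tethered alkoxide adds to C8a, and the C8 aryl anion, now flanked by two ether oxygens, is protonated by the amine. The closest known reaction type is the aryne-mediated ring closure of 3-(3-halophenyl)propoxides to chromans, a cine-substitution. Ring C closes in the 6-exo-dig mode with respect to the aryne bond, since only C8a ends up in the new ring. No stereocentre is formed, and C2 and C3 keep their configuration because the C2–O bond is never broken, unlike closures that pass through a benzylic cation. The step needs site selectivity for C8a over C8 and for H-8a over all other C–H bonds: the tether C3–C4–C4a can deliver oxygen only to C8a, the benzyloxy group on C7 favours carbanion character at C8, and the bromine that blocked C8 in step 15 is the only leaving group next to an aromatic hydrogen. The methanol quench leaves LiOMe, which should return the oxolane ester to the trans arrangement if the enolate was protonated from the wrong face.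

Step 18
Reactants: 27 (the flavan ester from step 17); 28 2,4-bis(benzyloxy)-1-bromobenzene
Product: 30 [2,4-bis(benzyloxy)phenyl][(2R,3R,4R,5S)-2-[4-(benzyloxy)phenyl]-4-{(S)-[4-(benzyloxy)phenyl][(2S,3R)-3,5,7-tris(benzyloxy)-2-[4-(benzyloxy)phenyl]-3,4-dihydro-2H-chromen-6-yl]methyl}-5-[2,4-bis(benzyloxy)phenyl]oxolan-3-yl]methanone, via Weinreb amide 29 (not isolated)
Conditions: MeNH(OMe)·HCl, iPrMgCl (2 equiv per amine salt), THF, −20 °C; then the aryllithium from 28 and n-BuLi (THF, −78 °C), −78 to 0 °C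
Reagents that add atoms: none
Why: Weinreb ketone synthesis run in one flask: the magnesium amide converts the methyl ester into the N-methoxy-N-methylamide and the aryllithium should then add once through a chelated tetrahedral intermediate, C3 of the oxolane keeping its trans configuration.

Step 19
Reactants: 30 (the decabenzyl ether from step 18)
Product: 31 (2,4-dihydroxyphenyl){(2R,3R,4R,5S)-5-(2,4-dihydroxyphenyl)-2-(4-hydroxyphenyl)-4-[(S)-(4-hydroxyphenyl)((2S,3R)-3,5,7-trihydroxy-2-(4-hydroxyphenyl)-3,4-dihydro-2H-chromen-6-yl)methyl]oxolan-3-yl}methanone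
Conditions: H2 (1 atm), Pd(OH)2 on carbon, THF–MeOH, rt
Reagents that add atoms: none
Why: Hydrogenolysis of all ten benzyl ethers under neutral conditions, which should leave the benzylic ring C–O bonds of the oxolane and the chroman and the aryl ketone intact; no stereocentre is affected.

**Compound list**

1 | 2,4-bis(benzyloxy)benzaldehyde | O=Cc1ccc(OCc2ccccc2)cc1OCc1ccccc1 | starting material
2 | (triphenyl-λ5-phosphanylidene)acetaldehyde | O=CC=P(c1ccccc1)(c1ccccc1)c1ccccc1 | starting material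
3 | (2E)-3-[2,4-bis(benzyloxy)phenyl]prop-2-enal | O=C/C=C/c1ccc(OCc2ccccc2)cc1OCc1ccccc1 | intermediate
4 | dimethyl 2-bromomalonate | COC(=O)C(Br)C(=O)OC | starting material
5 | dimethyl (2R,3S)-2-[2,4-bis(benzyloxy)phenyl]-3-formylcyclopropane-1,1-dicarboxylate (aryl and formyl trans) | COC(=O)C1(C(=O)OC)[C@@H](C=O)[C@@H]1c1ccc(OCc2ccccc2)cc1OCc1ccccc1 | intermediate
6 | dimethyl (2R,3S)-2-[2,4-bis(benzyloxy)phenyl]-3-(hydroxymethyl)cyclopropane-1,1-dicarboxylate | COC(=O)C1(C(=O)OC)[C@@H](CO)[C@@H]1c1ccc(OCc2ccccc2)cc1OCc1ccccc1 | intermediate (not isolated)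
7 | dimethyl (2R,3S)-2-[2,4-bis(benzyloxy)phenyl]-3-{[tert-butyl(diphenyl)silyl]oxymethyl}cyclopropane-1,1-dicarboxylate | COC(=O)C1(C(=O)OC)[C@@H](CO[Si](c2ccccc2)(c2ccccc2)C(C)(C)C)[C@@H]1c1ccc(OCc2ccccc2)cc1OCc1ccccc1 | intermediate
8 | 4-(benzyloxy)benzaldehyde | O=Cc1ccc(OCc2ccccc2)cc1 | starting material
9 | dimethyl (2S,4S,5S)-2-[4-(benzyloxy)phenyl]-5-[2,4-bis(benzyloxy)phenyl]-4-{[tert-butyl(diphenyl)silyl]oxymethyl}oxolane-3,3-dicarboxylate (substituents on C2, C4 and C5 on one face) | COC(=O)C1(C(=O)OC)[C@@H](CO[Si](c2ccccc2)(c2ccccc2)C(C)(C)C)[C@@H](c2ccc(OCc3ccccc3)cc2OCc2ccccc2)O[C@H]1c1ccc(OCc2ccccc2)cc1 | intermediate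
10 | methyl (2R,3R,4S,5S)-2-[4-(benzyloxy)phenyl]-5-[2,4-bis(benzyloxy)phenyl]-4-{[tert-butyl(diphenyl)silyl]oxymethyl}oxolane-3-carboxylate | COC(=O)[C@@H]1[C@@H](CO[Si](c2ccccc2)(c2ccccc2)C(C)(C)C)[C@@H](c2ccc(OCc3ccccc3)cc2OCc2ccccc2)O[C@H]1c1ccc(OCc2ccccc2)cc1 | intermediate
11 | methyl (2R,3R,4S,5S)-2-[4-(benzyloxy)phenyl]-5-[2,4-bis(benzyloxy)phenyl]-4-(hydroxymethyl)oxolane-3-carboxylate | COC(=O)[C@@H]1[C@@H](CO)[C@@H](c2ccc(OCc3ccccc3)cc2OCc2ccccc2)O[C@H]1c1ccc(OCc2ccccc2)cc1 | intermediate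
12 | methyl (2R,3R,4R,5S)-2-[4-(benzyloxy)phenyl]-5-[2,4-bis(benzyloxy)phenyl]-4-formyloxolane-3-carboxylate | COC(=O)[C@@H]1[C@@H](C=O)[C@@H](c2ccc(OCc3ccccc3)cc2OCc2ccccc2)O[C@H]1c1ccc(OCc2ccccc2)cc1 | intermediate
13 | [4-(benzyloxy)phenyl]magnesium bromide | Br[Mg]c1ccc(OCc2ccccc2)cc1 | starting material
14 | methyl (2R,3R,4S,5S)-2-[4-(benzyloxy)phenyl]-4-{[4-(benzyloxy)phenyl](hydroxy)methyl}-5-[2,4-bis(benzyloxy)phenyl]oxolane-3-carboxylate (both carbinol epimers) | COC(=O)[C@@H]1[C@@H](C(O)c2ccc(OCc3ccccc3)cc2)[C@@H](c2ccc(OCc3ccccc3)cc2OCc2ccccc2)O[C@H]1c1ccc(OCc2ccccc2)cc1 | intermediate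
15 | 5-bromo-2,4-dihydroxybenzaldehyde | O=Cc1cc(Br)c(O)cc1O | starting material
16 | 2,4-bis(benzyloxy)-5-bromobenzaldehyde | O=Cc1cc(Br)c(OCc2ccccc2)cc1OCc1ccccc1 | intermediate
17 | [2,4-bis(benzyloxy)-5-bromophenyl]methanol | OCc1cc(Br)c(OCc2ccccc2)cc1OCc1ccccc1 | intermediate
18 | 1,5-bis(benzyloxy)-2-bromo-4-(bromomethyl)benzene | BrCc1cc(Br)c(OCc2ccccc2)cc1OCc1ccccc1 | intermediate
19 | (4S)-4-benzyl-3-[(benzyloxy)acetyl]-1,3-oxazolidin-2-one | O=C(COCc1ccccc1)N1[C@@H](Cc2ccccc2)COC1=O | starting material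
20 | (4S)-4-benzyl-3-{(2R)-2-(benzyloxy)-3-[2,4-bis(benzyloxy)-5-bromophenyl]propanoyl}-1,3-oxazolidin-2-one | O=C([C@H](OCc1ccccc1)Cc1cc(Br)c(OCc2ccccc2)cc1OCc1ccccc1)N1[C@@H](Cc2ccccc2)COC1=O | intermediate
21 | (2R)-2-(benzyloxy)-3-[2,4-bis(benzyloxy)-5-bromophenyl]-N-methoxy-N-methylpropanamide | CON(C)C(=O)[C@H](OCc1ccccc1)Cc1cc(Br)c(OCc2ccccc2)cc1OCc1ccccc1 | intermediate
22 | (2R)-2-(benzyloxy)-1-[4-(benzyloxy)phenyl]-3-[2,4-bis(benzyloxy)-5-bromophenyl]propan-1-one | O=C(c1ccc(OCc2ccccc2)cc1)[C@H](OCc1ccccc1)Cc1cc(Br)c(OCc2ccccc2)cc1OCc1ccccc1 | intermediate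
23 | methyl (2R,3R,4R,5S)-2-[4-(benzyloxy)phenyl]-4-{[4-(benzyloxy)phenyl][(2,2,2-trichloroethanimidoyl)oxy]methyl}-5-[2,4-bis(benzyloxy)phenyl]oxolane-3-carboxylate | COC(=O)[C@@H]1[C@@H](C(OC(=N)C(Cl)(Cl)Cl)c2ccc(OCc3ccccc3)cc2)[C@@H](c2ccc(OCc3ccccc3)cc2OCc2ccccc2)O[C@H]1c1ccc(OCc2ccccc2)cc1 | intermediate (not isolated)
24 | methyl (2R,3R,4R,5S)-2-[4-(benzyloxy)phenyl]-4-{(S)-[4-(benzyloxy)phenyl][2,6-bis(benzyloxy)-3-bromo-5-{(2R)-2-(benzyloxy)-3-[4-(benzyloxy)phenyl]-3-oxopropyl}phenyl]methyl}-5-[2,4-bis(benzyloxy)phenyl]oxolane-3-carboxylate | COC(=O)[C@@H]1[C@@H]([C@@H](c2ccc(OCc3ccccc3)cc2)c2c(OCc3ccccc3)c(Br)cc(c2OCc2ccccc2)C[C@@H](OCc2ccccc2)C(=O)c2ccc(OCc3ccccc3)cc2)[C@@H](c2ccc(OCc3ccccc3)cc2OCc2ccccc2)O[C@H]1c1ccc(OCc2ccccc2)cc1 | intermediate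
25 | methyl (2R,3R,4R,5S)-2-[4-(benzyloxy)phenyl]-4-{(S)-[4-(benzyloxy)phenyl][2,6-bis(benzyloxy)-3-bromo-5-{(2R,3S)-2-(benzyloxy)-3-[4-(benzyloxy)phenyl]-3-hydroxypropyl}phenyl]methyl}-5-[2,4-bis(benzyloxy)phenyl]oxolane-3-carboxylate | COC(=O)[C@@H]1[C@@H]([C@@H](c2ccc(OCc3ccccc3)cc2)c2c(OCc3ccccc3)c(Br)cc(c2OCc2ccccc2)C[C@@H](OCc2ccccc2)[C@@H](O)c2ccc(OCc3ccccc3)cc2)[C@@H](c2ccc(OCc3ccccc3)cc2OCc2ccccc2)O[C@H]1c1ccc(OCc2ccccc2)cc1 | intermediate
26 | aryne from 25: ring A with a C8–C8a triple bond, formed as its lithium alkoxide and shown in the neutral form | COC(=O)[C@@H]1[C@@H]([C@@H](c2ccc(OCc3ccccc3)cc2)C2=C(OCc3ccccc3)C#CC(=C2OCc2ccccc2)C[C@@H](OCc2ccccc2)[C@@H](O)c2ccc(OCc3ccccc3)cc2)[C@@H](c2ccc(OCc3ccccc3)cc2OCc2ccccc2)O[C@H]1c1ccc(OCc2ccccc2)cc1 | intermediate (not isolated)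
27 | methyl (2R,3R,4R,5S)-2-[4-(benzyloxy)phenyl]-4-{(S)-[4-(benzyloxy)phenyl][(2S,3R)-3,5,7-tris(benzyloxy)-2-[4-(benzyloxy)phenyl]-3,4-dihydro-2H-chromen-6-yl]methyl}-5-[2,4-bis(benzyloxy)phenyl]oxolane-3-carboxylate | COC(=O)[C@@H]1[C@@H]([C@@H](c2ccc(OCc3ccccc3)cc2)c2c(OCc3ccccc3)cc3c(c2OCc2ccccc2)C[C@@H](OCc2ccccc2)[C@H](c2ccc(OCc4ccccc4)cc2)O3)[C@@H](c2ccc(OCc3ccccc3)cc2OCc2ccccc2)O[C@H]1c1ccc(OCc2ccccc2)cc1 | intermediate
28 | 2,4-bis(benzyloxy)-1-bromobenzene | Brc1ccc(OCc2ccccc2)cc1OCc1ccccc1 | starting material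
29 | N-methoxy-N-methylamide corresponding to ester 27 | CON(C)C(=O)[C@@H]1[C@@H]([C@@H](c2ccc(OCc3ccccc3)cc2)c2c(OCc3ccccc3)cc3c(c2OCc2ccccc2)C[C@@H](OCc2ccccc2)[C@H](c2ccc(OCc4ccccc4)cc2)O3)[C@@H](c2ccc(OCc3ccccc3)cc2OCc2ccccc2)O[C@H]1c1ccc(OCc2ccccc2)cc1 | intermediate (not isolated)
30 | [2,4-bis(benzyloxy)phenyl][(2R,3R,4R,5S)-2-[4-(benzyloxy)phenyl]-4-{(S)-[4-(benzyloxy)phenyl][(2S,3R)-3,5,7-tris(benzyloxy)-2-[4-(benzyloxy)phenyl]-3,4-dihydro-2H-chromen-6-yl]methyl}-5-[2,4-bis(benzyloxy)phenyl]oxolan-3-yl]methanone | O=C(c1ccc(OCc4ccccc4)cc1OCc1ccccc1)[C@@H]1[C@@H]([C@@H](c2ccc(OCc3ccccc3)cc2)c2c(OCc3ccccc3)cc3c(c2OCc2ccccc2)C[C@@H](OCc2ccccc2)[C@H](c2ccc(OCc4ccccc4)cc2)O3)[C@@H](c2ccc(OCc3ccccc3)cc2OCc2ccccc2)O[C@H]1c1ccc(OCc2ccccc2)cc1 | intermediate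
31 | (2,4-dihydroxyphenyl){(2R,3R,4R,5S)-5-(2,4-dihydroxyphenyl)-2-(4-hydroxyphenyl)-4-[(S)-(4-hydroxyphenyl)((2S,3R)-3,5,7-trihydroxy-2-(4-hydroxyphenyl)-3,4-dihydro-2H-chromen-6-yl)methyl]oxolan-3-yl}methanone | O=C(c1ccc(O)cc1O)[C@@H]1[C@@H]([C@@H](c2ccc(O)cc2)c2c(O)cc3c(c2O)C[C@@H](O)[C@H](c2ccc(O)cc2)O3)[C@@H](c2ccc(O)cc2O)O[C@H]1c1ccc(O)cc1 | target

**Count**

Total steps: 19. Longest linear sequence: 13 steps (steps 1–8, then 15–19); the ring A piece takes 6 steps (9–14).

**Steps most likely to fail**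

Step 15. The risks are poor facial selectivity in the attack on the benzylic cation, loss of H-4 from the cation to give a styrene, and slow attack by the crowded arene carbon. The fallback replaces substrate control at a free cation by catalyst control at a neutral para-quinone methide. It sets out from aldehyde 12: addition of {4-[tert-butyl(dimethyl)silyloxy]phenyl}magnesium bromide (THF, −78 °C) should give the silyl-protected carbinol F1, and Bu4NF/AcOH the 4-hydroxyphenyl carbinol F2. A chiral BINOL-derived phosphoric acid (toluene, 0 °C) should dehydrate F2 to the para-quinone methide in the flask and direct the 1,6-addition of arene 22, giving the phenol F3. Benzylation (BnBr, K2CO3, DMF) returns to the route at 24.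

Step 17. The risks are metalation at other sites, rearrangement of benzyl ethers, or base-induced opening of the ester-bearing oxolane in the large substrate. The fallback closes ring C before the union and blocks C8 afresh. It sets out from ketone 22: Zn(BH4)2 should give the anti alcohol F4, and lithium 2,2,6,6-tetramethylpiperidide (THF, −78 to −20 °C) the flavan F5 by the same aryne closure on a substrate without ester or diarylmethine hydrogen. N-Bromosuccinimide (CH2Cl2, −78 °C) should brominate C8 to give the 8-bromoflavan F6. Friedel–Crafts union of F6 with imidate 23 (Me3SiOTf cat., −78 °C), where only C6 is open, gives the 8-bromo ester F7. Bu3SnH/AIBN (toluene, 80 °C) removes the bromine and returns to the route at 27.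

Step 4. The risk is ionisation of the cyclopropane to a free benzylic cation before the aldehyde attacks, since the 2,4-dialkoxyphenyl group is a very strong donor; this would erode the inversion at C5 and the 4,5-cis relationship. The fallback weakens the donor with pivalate esters. It sets out from ylide 2, with commercial 2,4-dihydroxybenzaldehyde as a further starting material. Pivaloyl chloride/pyridine gives the bis(pivalate) aldehyde F8, Wittig reaction with 2 the enal F9, and the cyclopropanation of step 2 with 4 the cyclopropane aldehyde F10. Reduction and silylation as in step 3 give the silyl ether F11, and annulation with 8 (Sn(OTf)2, CH2Cl2, 0 °C to rt) the oxolane diester F12. K2CO3 in MeOH followed by BnBr in DMF exchanges the two pivalates for benzyl ethers and returns to the route at 9.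

**Further compounds**

F1 | step 15 | methyl (2R,3R,4S,5S)-2-[4-(benzyloxy)phenyl]-5-[2,4-bis(benzyloxy)phenyl]-4-[{4-[tert-butyl(dimethyl)silyloxy]phenyl}(hydroxy)methyl]oxolane-3-carboxylate | COC(=O)[C@@H]1[C@@H](C(O)c2ccc(O[Si](C)(C)C(C)(C)C)cc2)[C@@H](c2ccc(OCc3ccccc3)cc2OCc2ccccc2)O[C@H]1c1ccc(OCc2ccccc2)cc1
F2 | step 15 | methyl (2R,3R,4S,5S)-2-[4-(benzyloxy)phenyl]-5-[2,4-bis(benzyloxy)phenyl]-4-[hydroxy(4-hydroxyphenyl)methyl]oxolane-3-carboxylate | COC(=O)[C@@H]1[C@@H](C(O)c2ccc(O)cc2)[C@@H](c2ccc(OCc3ccccc3)cc2OCc2ccccc2)O[C@H]1c1ccc(OCc2ccccc2)cc1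
F3 | step 15 | analogue of 24 with a free 4-hydroxyphenyl group on the (S)-diarylmethine carbon | COC(=O)[C@@H]1[C@@H]([C@@H](c2ccc(O)cc2)c2c(OCc3ccccc3)c(Br)cc(c2OCc2ccccc2)C[C@@H](OCc2ccccc2)C(=O)c2ccc(OCc3ccccc3)cc2)[C@@H](c2ccc(OCc3ccccc3)cc2OCc2ccccc2)O[C@H]1c1ccc(OCc2ccccc2)cc1
F4 | step 17 | (1S,2R)-2-(benzyloxy)-1-[4-(benzyloxy)phenyl]-3-[2,4-bis(benzyloxy)-5-bromophenyl]propan-1-ol | O[C@@H](c1ccc(OCc2ccccc2)cc1)[C@H](OCc1ccccc1)Cc1cc(Br)c(OCc2ccccc2)cc1OCc1ccccc1
F5 | step 17 | (2S,3R)-3,5,7-tris(benzyloxy)-2-[4-(benzyloxy)phenyl]-3,4-dihydro-2H-chromene | c1c(OCc3ccccc3)cc2c(c1OCc1ccccc1)C[C@@H](OCc1ccccc1)[C@H](c1ccc(OCc3ccccc3)cc1)O2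
F6 | step 17 | (2S,3R)-3,5,7-tris(benzyloxy)-2-[4-(benzyloxy)phenyl]-8-bromo-3,4-dihydro-2H-chromene | c1c(OCc3ccccc3)c(Br)c2c(c1OCc1ccccc1)C[C@@H](OCc1ccccc1)[C@H](c1ccc(OCc3ccccc3)cc1)O2
F7 | step 17 | 8-bromo analogue of 27 (bromine on C8 of the chromene) | COC(=O)[C@@H]1[C@@H]([C@@H](c2ccc(OCc3ccccc3)cc2)c2c(OCc3ccccc3)c(Br)c3c(c2OCc2ccccc2)C[C@@H](OCc2ccccc2)[C@H](c2ccc(OCc4ccccc4)cc2)O3)[C@@H](c2ccc(OCc3ccccc3)cc2OCc2ccccc2)O[C@H]1c1ccc(OCc2ccccc2)cc1
F8 | step 4 | 4-formyl-1,3-phenylene bis(2,2-dimethylpropanoate) | O=Cc1ccc(OC(=O)C(C)(C)C)cc1OC(=O)C(C)(C)C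
F9 | step 4 | 4-[(1E)-3-oxoprop-1-en-1-yl]-1,3-phenylene bis(2,2-dimethylpropanoate) | O=C/C=C/c1ccc(OC(=O)C(C)(C)C)cc1OC(=O)C(C)(C)C
F10 | step 4 | dimethyl (2R,3S)-2-[2,4-bis(2,2-dimethylpropanoyloxy)phenyl]-3-formylcyclopropane-1,1-dicarboxylate | COC(=O)C1(C(=O)OC)[C@@H](C=O)[C@@H]1c1ccc(OC(=O)C(C)(C)C)cc1OC(=O)C(C)(C)C
F11 | step 4 | dimethyl (2R,3S)-2-[2,4-bis(2,2-dimethylpropanoyloxy)phenyl]-3-{[tert-butyl(diphenyl)silyl]oxymethyl}cyclopropane-1,1-dicarboxylate | COC(=O)C1(C(=O)OC)[C@@H](CO[Si](c2ccccc2)(c2ccccc2)C(C)(C)C)[C@@H]1c1ccc(OC(=O)C(C)(C)C)cc1OC(=O)C(C)(C)C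
F12 | step 4 | dimethyl (2S,4S,5S)-2-[4-(benzyloxy)phenyl]-5-[2,4-bis(2,2-dimethylpropanoyloxy)phenyl]-4-{[tert-butyl(diphenyl)silyl]oxymethyl}oxolane-3,3-dicarboxylate | COC(=O)C1(C(=O)OC)[C@@H](CO[Si](c2ccccc2)(c2ccccc2)C(C)(C)C)[C@@H](c2ccc(OC(=O)C(C)(C)C)cc2OC(=O)C(C)(C)C)O[C@H]1c1ccc(OCc2ccccc2)cc1
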